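**Retrosynthetic overview**
- The (Z)-p-coumarate is built last on the ring alcohol: acylation with a bis(trifluoroethyl) phosphonoacetic acid, then Z-selective Horner–Wadsworth–Emmons olefination with silylated 4-hydroxybenzaldehyde.
- The only ring, the 11-membered carbocycle, is closed by a low-valent titanium keto-aldehyde coupling that forms the C7=C8 E-alkene.
- The keto aldehyde comes from a homopropargylic silyl ether by Zr-catalysed methylalumination and Cu-catalysed 1,4-addition to methyl vinyl ketone (C3=C4 E-alkene).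
- The homopropargylic carbinol comes from a catalytic enantioselective mono-propargylation of C2v-symmetric 3,3-dimethylpentanedial, with the second formyl group trapped as a dithiane in the same flask. This one step breaks the symmetry and sets the only stereocentre (S).
- Ring order: open chain through step 5, the carbocycle closes in step 6, the arene enters in step 10.

Assumption: 3,3-dimethylpentane-1,5-diol and 2-[bis(2,2,2-trifluoroethoxy)phosphoryl]acetic acid are bought; the R phosphoric acid is taken to give Re-face attack as it does with benzaldehyde, otherwise its mirror image is used.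

**Step 1**
Reactants: 1 3,3-dimethylpentane-1,5-diol
Product: 2 3,3-dimethylpentanedial
Conditions: (COCl)2, DMSO, CH2Cl2, −78 °C; Et3N, −78 → 0 °C; used crude
Reagents that add atoms: none
Why: Swern oxidation activates both hydroxyls at −78 °C before base is added, so both are oxidised together and no lactol forms that could go on to the lactone.

**Step 2**
Reactants: 2 3,3-dimethylpentanedial (2.5 equiv); 3 allenylboronic acid pinacol ester; 4 propane-1,3-dithiol
Product: 6 (4S)-1-(1,3-dithian-2-yl)-2,2-dimethylhept-6-yn-4-ol, via boronate aldehyde 5 (not isolated)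
Conditions: (R)-3,3′-bis(2,4,6-triisopropylphenyl)-1,1′-binaphthyl-2,2′-diyl hydrogen phosphate (5 mol %), 4 Å molecular sieves, toluene, −20 °C; then 4, BF3·OEt2 (20 mol %), −20 → 0 °C; aq NaHCO3
Reagents that add atoms: allenylboronic acid pinacol ester 3, C=C=CB1OC(C)(C)C(C)(C)O1; propane-1,3-dithiol 4, SCCCS
Why: Chiral phosphoric acid-catalysed propargylation through a closed six-membered boronate transition state adds to the Re face of one of the two equivalent formyl groups (S carbinol), the excess of 2 keeps double addition low, and thioacetalisation of the remaining formyl group stops the δ-hydroxy aldehyde closing to a lactol.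

**Step 3**
Reactants: 6 (4S)-1-(1,3-dithian-2-yl)-2,2-dimethylhept-6-yn-4-ol
Product: 7 tert-butyl{[(4S)-1-(1,3-dithian-2-yl)-2,2-dimethylhept-6-yn-4-yl]oxy}dimethylsilane
Conditions: TBSOTf, 2,6-lutidine, CH2Cl2, −78 → 0 °C
Reagents that add atoms: tert-butyldimethylsilyl trifluoromethanesulfonate, CC(C)(C)[Si](C)(C)OS(=O)(=O)C(F)(F)F
Why: Silyl ether formation protects the carbinol for the organoaluminium and titanium steps without touching the stereocentre.

**Step 4**
Reactants: 7 tert-butyl{[(4S)-1-(1,3-dithian-2-yl)-2,2-dimethylhept-6-yn-4-yl]oxy}dimethylsilane; 8 methyl vinyl ketone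
Product: 10 (5E,8S)-8-[(tert-butyldimethylsilyl)oxy]-11-(1,3-dithian-2-yl)-6,10,10-trimethylundec-5-en-2-one, via alkenylalane 9 (not isolated)
Conditions: Me3Al (2.2 equiv), Cp2ZrCl2 (25 mol %), CH2Cl2, 0 °C → rt; volatiles off in vacuo; THF, CuBr·SMe2 (10 mol %), 8, −40 → −10 °C; aq NH4Cl
Reagents that add atoms: trimethylaluminium, C[Al](C)C; methyl vinyl ketone 8, CC(=O)C=C
Why: Negishi zirconium-catalysed methylalumination adds methyl and aluminium syn with aluminium at the terminus, and copper-catalysed conjugate addition of the alkenylalane to the enone proceeds with retention, which fixes the E-trisubstituted alkene and delivers the methyl ketone.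

**Step 5**
Reactants: 10 (5E,8S)-8-[(tert-butyldimethylsilyl)oxy]-11-(1,3-dithian-2-yl)-6,10,10-trimethylundec-5-en-2-one
Product: 11 (5S,7E)-5-[(tert-butyldimethylsilyl)oxy]-3,3,7-trimethyl-11-oxododec-7-enal
Conditions: MeI (10 equiv), CaCO3, MeCN/H2O 9:1, 45 °C
Reagents that add atoms: water, O
Why: S-methylation makes the dithiane a leaving group and buffered hydrolysis frees the aldehyde under near-neutral conditions that leave the silyl ether, ketone and alkene alone.

**Step 6**
Reactants: 11 (5S,7E)-5-[(tert-butyldimethylsilyl)oxy]-3,3,7-trimethyl-11-oxododec-7-enal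
Product: 12 tert-butyldimethyl{[(1S,3E,7E)-3,7,10,10-tetramethylcycloundeca-3,7-dien-1-yl]oxy}silane
Conditions: TiCl3(DME)1.5 (10 equiv), Zn(Cu) couple (25 equiv), DME, reflux; 11 added by syringe pump over 30 h (final about 2 mM), then 6 h reflux
Reagents that add atoms: none
Why: McMurry coupling joins ketone and aldehyde carbons on low-valent titanium and deoxygenates the diolate, high dilution favours the 11-membered ring, and the E-trisubstituted alkene is the less strained isomer, as in the keto-aldehyde closure known for the parent humulene ring.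

**Step 7**
Reactants: 12 tert-butyldimethyl{[(1S,3E,7E)-3,7,10,10-tetramethylcycloundeca-3,7-dien-1-yl]oxy}silane
Product: 13 (1S,3E,7E)-3,7,10,10-tetramethylcycloundeca-3,7-dien-1-ol
Conditions: Bu4NF, THF, rt → 40 °C
Reagents that add atoms: none
Why: Fluoride-mediated desilylation frees the secondary alcohol without acid, which the transannularly reactive diene would not tolerate.

**Step 8**
Reactants: 13 (1S,3E,7E)-3,7,10,10-tetramethylcycloundeca-3,7-dien-1-ol; 14 2-[bis(2,2,2-trifluoroethoxy)phosphoryl]acetic acid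
Product: 15 (1S,3E,7E)-3,7,10,10-tetramethylcycloundeca-3,7-dien-1-yl 2-[bis(2,2,2-trifluoroethoxy)phosphoryl]acetate
Conditions: DCC, DMAP (10 mol %), CH2Cl2, 0 °C → rt
Reagents that add atoms: 2-[bis(2,2,2-trifluoroethoxy)phosphoryl]acetic acid 14, OC(=O)CP(=O)(OCC(F)(F)F)OCC(F)(F)F
Why: Steglich esterification acylates the hindered secondary alcohol at oxygen with retention at C1 and installs the Still–Gennari phosphonate.

**Step 9**
Reactants: 16 4-hydroxybenzaldehyde
Product: 17 4-[(tert-butyldimethylsilyl)oxy]benzaldehyde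
Conditions: TBSCl, imidazole, DMF, rt
Reagents that add atoms: tert-butyldimethylsilyl chloride, CC(C)(C)[Si](C)(C)Cl
Why: Silylation removes the acidic phenol so the aldehyde stays electrophilic in the low-temperature olefination.

**Step 10**
Reactants: 15 (1S,3E,7E)-3,7,10,10-tetramethylcycloundeca-3,7-dien-1-yl 2-[bis(2,2,2-trifluoroethoxy)phosphoryl]acetate; 17 4-[(tert-butyldimethylsilyl)oxy]benzaldehyde
Product: 20 (1S,3E,7E)-3,7,10,10-tetramethylcycloundeca-3,7-dien-1-yl (2Z)-3-(4-hydroxyphenyl)prop-2-enoate, via potassium phosphonate 18 (not isolated), via silyl-protected ester 19 (not isolated)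
Conditions: KN(SiMe3)2 (1.05 equiv), 18-crown-6 (3 equiv), THF, −78 °C; 17, −78 °C, 2 h; then AcOH (1.5 equiv), Bu4NF (1.2 equiv), 0 °C, 15 min; dark
Reagents that add atoms: 4-[(tert-butyldimethylsilyl)oxy]benzaldehyde 17, O=Cc1ccc(O[Si](C)(C)C(C)(C)C)cc1
Why: Still–Gennari olefination with the electron-poor phosphonate and a crown-separated potassium ion collapses the kinetic adduct before it equilibrates to give the Z-cinnamate, and acetic acid-buffered fluoride then frees the phenol without forming the phenoxide that would isomerise the alkene.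

**Compound list**
1 | 3,3-dimethylpentane-1,5-diol | OCCC(C)(C)CCO | starting material
2 | 3,3-dimethylpentanedial | O=CCC(C)(C)CC=O | intermediate
3 | allenylboronic acid pinacol ester (4,4,5,5-tetramethyl-2-(propa-1,2-dien-1-yl)-1,3,2-dioxaborolane) | C=C=CB1OC(C)(C)C(C)(C)O1 | starting material
4 | propane-1,3-dithiol | SCCCS | starting material
5 | (5S)-3,3-dimethyl-5-[(4,4,5,5-tetramethyl-1,3,2-dioxaborolan-2-yl)oxy]oct-7-ynal | O=CCC(C)(C)C[C@H](OB1OC(C)(C)C(C)(C)O1)CC#C | intermediate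
6 | (4S)-1-(1,3-dithian-2-yl)-2,2-dimethylhept-6-yn-4-ol | S1CCCSC1CC(C)(C)C[C@H](O)CC#C | intermediate
7 | tert-butyl{[(4S)-1-(1,3-dithian-2-yl)-2,2-dimethylhept-6-yn-4-yl]oxy}dimethylsilane | S1CCCSC1CC(C)(C)C[C@H](O[Si](C)(C)C(C)(C)C)CC#C | intermediate
8 | methyl vinyl ketone (but-3-en-2-one) | CC(=O)C=C | starting material
9 | [(1E,4S)-4-[(tert-butyldimethylsilyl)oxy]-7-(1,3-dithian-2-yl)-2,6,6-trimethylhept-1-en-1-yl]dimethylalane | S1CCCSC1CC(C)(C)C[C@H](O[Si](C)(C)C(C)(C)C)C/C(C)=C/[Al](C)C | intermediate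
10 | (5E,8S)-8-[(tert-butyldimethylsilyl)oxy]-11-(1,3-dithian-2-yl)-6,10,10-trimethylundec-5-en-2-one | S1CCCSC1CC(C)(C)C[C@H](O[Si](C)(C)C(C)(C)C)C/C(C)=C/CCC(C)=O | intermediate
11 | (5S,7E)-5-[(tert-butyldimethylsilyl)oxy]-3,3,7-trimethyl-11-oxododec-7-enal | O=CCC(C)(C)C[C@H](O[Si](C)(C)C(C)(C)C)C/C(C)=C/CCC(C)=O | intermediate
12 | tert-butyldimethyl{[(1S,3E,7E)-3,7,10,10-tetramethylcycloundeca-3,7-dien-1-yl]oxy}silane | C/C1=C\CC(C)(C)C[C@H](O[Si](C)(C)C(C)(C)C)C/C(C)=C/CC1 | intermediate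
13 | (1S,3E,7E)-3,7,10,10-tetramethylcycloundeca-3,7-dien-1-ol | C/C1=C\CC(C)(C)C[C@H](O)C/C(C)=C/CC1 | intermediate
14 | 2-[bis(2,2,2-trifluoroethoxy)phosphoryl]acetic acid | OC(=O)CP(=O)(OCC(F)(F)F)OCC(F)(F)F | starting material
15 | (1S,3E,7E)-3,7,10,10-tetramethylcycloundeca-3,7-dien-1-yl 2-[bis(2,2,2-trifluoroethoxy)phosphoryl]acetate | C/C1=C\CC(C)(C)C[C@H](OC(=O)CP(=O)(OCC(F)(F)F)OCC(F)(F)F)C/C(C)=C/CC1 | intermediate
16 | 4-hydroxybenzaldehyde | O=Cc1ccc(O)cc1 | starting material
17 | 4-[(tert-butyldimethylsilyl)oxy]benzaldehyde | O=Cc1ccc(O[Si](C)(C)C(C)(C)C)cc1 | intermediate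
18 | potassium salt of the phosphonate carbanion of 15 (potassium 1-[bis(2,2,2-trifluoroethoxy)phosphoryl]-2-oxo-2-{[(1S,3E,7E)-3,7,10,10-tetramethylcycloundeca-3,7-dien-1-yl]oxy}ethan-1-ide) | C/C1=C\CC(C)(C)C[C@H](OC(=O)[CH-]P(=O)(OCC(F)(F)F)OCC(F)(F)F)C/C(C)=C/CC1.[K+] | intermediate
19 | (1S,3E,7E)-3,7,10,10-tetramethylcycloundeca-3,7-dien-1-yl (2Z)-3-{4-[(tert-butyldimethylsilyl)oxy]phenyl}prop-2-enoate | C/C1=C\CC(C)(C)C[C@H](OC(=O)/C=C\c2ccc(O[Si](C)(C)C(C)(C)C)cc2)C/C(C)=C/CC1 | intermediate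
20 | (1S,3E,7E)-3,7,10,10-tetramethylcycloundeca-3,7-dien-1-yl (2Z)-3-(4-hydroxyphenyl)prop-2-enoate | C/C1=C\CC(C)(C)C[C@H](OC(=O)/C=C\c2ccc(O)cc2)C/C(C)=C/CC1 | target

**Step count**
Total steps: 10. Longest linear sequence: 9 (steps 1 to 8, then step 10; step 9 is a one-step side branch).

**Three steps most likely to fail**

Step 2 (enantioselectivity on a β-quaternary aliphatic aldehyde and mono- versus bis-addition). The fallback sets out from 2 and comes back at 6, replacing asymmetric catalysis by resolution. Zinc dust and propargyl bromide in THF/aq NH4Cl (Barbier) give the racemic lactol 4,4-dimethyl-6-(prop-2-yn-1-yl)oxan-2-ol F1. Propane-1,3-dithiol with BF3·OEt2 opens it to racemic 1-(1,3-dithian-2-yl)-2,2-dimethylhept-6-yn-4-ol F2. Burkholderia cepacia lipase with vinyl acetate in MTBE should acylate the S enantiomer (Kazlauskas model, propargyl as the medium group and the neopentyl arm as the large group) to (4S)-1-(1,3-dithian-2-yl)-2,2-dimethylhept-6-yn-4-yl acetate F3. F3 is separated from the unreacted R half of F2, and K2CO3 in MeOH returns 6.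

Step 4 (the dithiane may slow the zirconium step, and the alane may transfer methyl or polymerise the enone). The fallback sets out from 7 and comes back at 10, replacing aluminium by boron and copper by rhodium. Copper-catalysed syn-methylboration of the alkyne (CuCl, Xantphos, NaOtBu, B2pin2, MeI, THF) gives 2-[(1E,4S)-4-[(tert-butyldimethylsilyl)oxy]-7-(1,3-dithian-2-yl)-2,6,6-trimethylhept-1-en-1-yl]-4,4,5,5-tetramethyl-1,3,2-dioxaborolane F4. Rhodium-catalysed 1,4-addition of F4 to 8 ([RhCl(cod)]2, KOH, dioxane/H2O, 50 °C) then gives 10.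

Step 6 (the riskiest: macrocyclisation yield and E/Z ratio of the new alkene). The fallback sets out from 7 and comes back at 12, closing the ring at the C4–C5 single bond by B-alkyl Suzuki–Miyaura coupling instead of forming the C7=C8 alkene last.
- Alkenylalane 9 is made as in step 4 and quenched with I2 to give tert-butyl{[(1E,4S)-7-(1,3-dithian-2-yl)-1-iodo-2,6,6-trimethylhept-1-en-4-yl]oxy}dimethylsilane F5.
- MeI/CaCO3 in wet MeCN frees (5S,7E)-5-[(tert-butyldimethylsilyl)oxy]-8-iodo-3,3,7-trimethyloct-7-enal F6.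
- The stabilised ylide 2-(triphenylphosphoranylidene)propanal in toluene at 80 °C sets the second E-trisubstituted alkene in (2E,7S,9E)-7-[(tert-butyldimethylsilyl)oxy]-10-iodo-2,5,5,9-tetramethyldeca-2,9-dienal F7.
- Ph3P=CH2 in THF gives tert-butyl{[(1E,4S,8E)-1-iodo-2,6,6,9-tetramethylundeca-1,8,10-trien-4-yl]oxy}dimethylsilane F8.
- 9-BBN-H adds to the terminal vinyl group to give 9-[(3E,8S,10E)-8-[(tert-butyldimethylsilyl)oxy]-11-iodo-3,6,6,10-tetramethylundeca-3,10-dien-1-yl]-9-borabicyclo[3.3.1]nonane F9, which is not isolated.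
- Pd(dppf)Cl2, AsPh3 and Cs2CO3 in DMF/THF/H2O at high dilution close the ring to 12.

**Further compounds**
F1 | step 2 | 4,4-dimethyl-6-(prop-2-yn-1-yl)oxan-2-ol (racemic) | OC1CC(C)(C)CC(CC#C)O1
F2 | step 2 | 1-(1,3-dithian-2-yl)-2,2-dimethylhept-6-yn-4-ol (racemic) | S1CCCSC1CC(C)(C)CC(O)CC#C
F3 | step 2 | (4S)-1-(1,3-dithian-2-yl)-2,2-dimethylhept-6-yn-4-yl acetate | S1CCCSC1CC(C)(C)C[C@H](OC(C)=O)CC#C
F4 | step 4 | 2-[(1E,4S)-4-[(tert-butyldimethylsilyl)oxy]-7-(1,3-dithian-2-yl)-2,6,6-trimethylhept-1-en-1-yl]-4,4,5,5-tetramethyl-1,3,2-dioxaborolane | S1CCCSC1CC(C)(C)C[C@H](O[Si](C)(C)C(C)(C)C)C/C(C)=C/B1OC(C)(C)C(C)(C)O1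
F5 | step 6 | tert-butyl{[(1E,4S)-7-(1,3-dithian-2-yl)-1-iodo-2,6,6-trimethylhept-1-en-4-yl]oxy}dimethylsilane | S1CCCSC1CC(C)(C)C[C@H](O[Si](C)(C)C(C)(C)C)C/C(C)=C/I
F6 | step 6 | (5S,7E)-5-[(tert-butyldimethylsilyl)oxy]-8-iodo-3,3,7-trimethyloct-7-enal | O=CCC(C)(C)C[C@H](O[Si](C)(C)C(C)(C)C)C/C(C)=C/I
F7 | step 6 | (2E,7S,9E)-7-[(tert-butyldimethylsilyl)oxy]-10-iodo-2,5,5,9-tetramethyldeca-2,9-dienal | O=C/C(C)=C/CC(C)(C)C[C@H](O[Si](C)(C)C(C)(C)C)C/C(C)=C/I
F8 | step 6 | tert-butyl{[(1E,4S,8E)-1-iodo-2,6,6,9-tetramethylundeca-1,8,10-trien-4-yl]oxy}dimethylsilane | C=C/C(C)=C/CC(C)(C)C[C@H](O[Si](C)(C)C(C)(C)C)C/C(C)=C/I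
F9 | step 6 | 9-[(3E,8S,10E)-8-[(tert-butyldimethylsilyl)oxy]-11-iodo-3,6,6,10-tetramethylundeca-3,10-dien-1-yl]-9-borabicyclo[3.3.1]nonane | B1(CC/C(C)=C/CC(C)(C)C[C@H](O[Si](C)(C)C(C)(C)C)C/C(C)=C/I)C2CCCC1CCC2
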